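**Plan**
Labels: A and B are the benzo and pyranone rings of the chromone, C is the resorcinol ring, and D is the δ-lactone. C and D carry isochromanone numbers. Feature: ring C has OH on C6 and C8 with the C7 methyl between them. It shares C4a–C8a with ring D, whose carbonyl C1 sits on C8a. This is the pattern left by a vinylketene (C8=C5–C4a=C8a) joined to a 1-siloxypropyne (C7≡C6).
Cuts: after two O-protecting groups are removed, ring C is opened at C7–C8, C5–C6 and C8–C8a. The ketene source, an acyl chloride, is then cut at C5–CH2 (malonate alkylation) and at C5–C4a (addition–elimination on a dihydropyranone).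
Forward: ring D is made first. Ring B is annulated onto ring A of a symmetric benzaldehyde whose CHO becomes the bridge CH2. Both halves are attached to one malonate carbon, and ring C closes last.
Stereochemistry: the only stereocentre, C3 (R), comes from ethyl (R)-3-hydroxybutanoate. Neither its C–O bond nor its hydrogen is touched afterwards.

Key step: step 13

Assumption: the carbon alpha to the carboxyl group in the acid and in its chloride is carried as a mixture of epimers and may equilibrate with the alkene-shifted glutaconic tautomer. All these forms give the same vinylketene, so no control is sought there.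

**Step 1**
Reactants: 1 4-hydroxy-2,6-dimethoxybenzaldehyde
Product: 2 4-hydroxy-3-iodo-2,6-dimethoxybenzaldehyde
Conditions: NIS (1.0 equiv), TFA (10 mol %), MeCN, 0 °C → rt
Reagents that add atoms: N-iodosuccinimide, O=C1CCC(=O)N1I
Why: Electrophilic aromatic iodination; the two open positions of 1 are equivalent and each lies ortho to the phenol and ortho/para to the methoxy groups, so one equivalent of the iodinating agent should give a single monoiodide.

**Step 2**
Reactants: 2 4-hydroxy-3-iodo-2,6-dimethoxybenzaldehyde; 3 propyne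
Product: 5 5,7-dimethoxy-2-methyl-4-oxo-4H-chromene-6-carbaldehyde, via ynone 4 (not isolated)
Conditions: PdCl2(dppf) (3 mol %), CO (10 bar), propyne (3 equiv), Et2NH, 100 °C, autoclave
Reagents that add atoms: carbon monoxide, [C-]#[O+]
Why: Carbonylative Sonogashira-type coupling of an o-iodophenol (oxidative addition to zerovalent palladium, CO insertion, alkynyl transfer) gives ynone 4, whose phenol adds 6-endo to the triple bond in the secondary-amine medium, which is the established carbonylative annulation to 2-substituted chromones; the aldehyde between the two methoxy groups is a spectator and marks chromone C6 unambiguously.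

**Step 3**
Reactants: 5 5,7-dimethoxy-2-methyl-4-oxo-4H-chromene-6-carbaldehyde
Product: 6 6-(hydroxymethyl)-5,7-dimethoxy-2-methyl-4H-chromen-4-one
Conditions: NaBH4 (0.5 equiv), MeOH/CH2Cl2, 0 °C
Reagents that add atoms: none
Why: Chemoselective borohydride 1,2-reduction, the aldehyde reacting much faster at 0 °C than the vinylogous-ester carbonyl of ring B.

**Step 4**
Reactants: 6 6-(hydroxymethyl)-5,7-dimethoxy-2-methyl-4H-chromen-4-one
Product: 7 6-(bromomethyl)-5,7-dimethoxy-2-methyl-4H-chromen-4-one
Conditions: PBr3 (0.4 equiv), CH2Cl2, 0 °C; used at once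
Reagents that add atoms: phosphorus tribromide, BrP(Br)Br
Why: Standard alcohol-to-bromide exchange through a phosphite ester (SN2), fast for a benzylic alcohol activated by two ortho methoxy groups, which is also why 7 is not stored.

**Step 5**
Reactants: 8 ethyl (R)-3-hydroxybutanoate; 9 tert-butyl acetate
Product: 10 tert-butyl (R)-5-hydroxy-3-oxohexanoate
Conditions: 9 (4 equiv), LiN(iPr)2 (4 equiv), THF, −78 °C; then 8, −78 → −20 °C; AcOH quench
Reagents that add atoms: none
Why: Crossed Claisen condensation; the excess enolate first takes the hydroxyl proton and then acylates at the ethyl ester, the product is shielded as its enolate, and the carbinol stereocentre is not an enolisable position.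

**Step 6**
Reactants: 10 tert-butyl (R)-5-hydroxy-3-oxohexanoate
Product: 11 (R)-4-hydroxy-6-methyl-5,6-dihydro-2H-pyran-2-one (enol form of the 2,4-dione)
Conditions: TFA, CH2Cl2, rt
Reagents that add atoms: none
Why: Acidolysis of the tert-butyl ester and lactonisation of the δ-hydroxy β-keto acid (acyl substitution closing six-membered ring D); the C–O bond at the stereocentre stays intact, so R is retained.

**Step 7**
Reactants: 11 (R)-4-hydroxy-6-methyl-5,6-dihydro-2H-pyran-2-one
Product: 12 (R)-6-methyl-2-oxo-5,6-dihydro-2H-pyran-4-yl 4-methylbenzenesulfonate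
Conditions: TsCl, Et3N, CH2Cl2, 0 °C
Reagents that add atoms: 4-toluenesulfonyl chloride, Cc1ccc(cc1)S(=O)(=O)Cl
Why: O-sulfonylation of the acidic enol of a β-keto lactone gives a vinylogous mixed anhydride set up for addition–elimination at its C4.

**Step 8**
Reactants: 12 (R)-6-methyl-2-oxo-5,6-dihydro-2H-pyran-4-yl 4-methylbenzenesulfonate; 13 di-tert-butyl malonate
Product: 14 di-tert-butyl 2-[(R)-6-methyl-2-oxo-5,6-dihydro-2H-pyran-4-yl]malonate
Conditions: 13 (2.2 equiv), NaH (2.1 equiv), THF, 0 °C → rt; 1 M HCl work-up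
Reagents that add atoms: none
Why: Conjugate addition–elimination (vinylic substitution) of a soft malonate anion at the β-carbon of the sulfonyloxy enoate; the second equivalent of anion deprotonates the more acidic product and so protects it, and this base is too weak for eliminative opening of the lactone.

**Step 9**
Reactants: 14 di-tert-butyl 2-[(R)-6-methyl-2-oxo-5,6-dihydro-2H-pyran-4-yl]malonate; 7 6-(bromomethyl)-5,7-dimethoxy-2-methyl-4H-chromen-4-one
Product: 15 di-tert-butyl 2-[(5,7-dimethoxy-2-methyl-4-oxo-4H-chromen-6-yl)methyl]-2-[(R)-6-methyl-2-oxo-5,6-dihydro-2H-pyran-4-yl]malonate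
Conditions: K2CO3, DMF, 0 °C → rt
Reagents that add atoms: none
Why: Malonate C-alkylation (SN2) with a very reactive benzylic bromide; the delocalised anion of 14 holds most of its charge in the diester half and should react at that carbon, which also leaves the ring alkene conjugated with the lactone, and carbonate is too weak to touch the chromone 2-methyl group.

**Step 10**
Reactants: 15 di-tert-butyl 2-[(5,7-dimethoxy-2-methyl-4-oxo-4H-chromen-6-yl)methyl]-2-[(R)-6-methyl-2-oxo-5,6-dihydro-2H-pyran-4-yl]malonate
Product: 17 3-(5,7-dimethoxy-2-methyl-4-oxo-4H-chromen-6-yl)-2-[(R)-6-methyl-2-oxo-5,6-dihydro-2H-pyran-4-yl]propanoic acid (both epimers at C2), via malonic diacid 16 (not isolated)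
Conditions: TFA/CH2Cl2, rt; evaporate; 1,4-dioxane, 90 °C
Reagents that add atoms: none
Why: Acidolysis of both tert-butyl esters followed by malonic acid decarboxylation, eased because the departing CO2 leaves an enediol conjugated with the unsaturated lactone, whereas the remaining carboxyl group lacks that second activating group and should survive at 90 °C; the new alpha centre forms without control and is erased in step 13.

**Step 11**
Reactants: 17 3-(5,7-dimethoxy-2-methyl-4-oxo-4H-chromen-6-yl)-2-[(R)-6-methyl-2-oxo-5,6-dihydro-2H-pyran-4-yl]propanoic acid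
Product: 18 3-(5,7-dimethoxy-2-methyl-4-oxo-4H-chromen-6-yl)-2-[(R)-6-methyl-2-oxo-5,6-dihydro-2H-pyran-4-yl]propanoyl chloride (both epimers at C2)
Conditions: 1-chloro-N,N,2-trimethylprop-1-en-1-amine (1.1 equiv), CH2Cl2, 0 °C → rt; evaporate, use crude
Reagents that add atoms: 1-chloro-N,N,2-trimethylprop-1-en-1-amine, CC(C)=C(Cl)N(C)C
Why: Neutral acid chloride formation with an α-chloroenamine (through an acyloxyiminium chloride), which avoids HCl and Vilsmeier-type species that could attack the basic chromone carbonyl or start premature enolisation.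

**Step 12**
Reactants: 3 propyne
Product: 21 1-(triisopropylsiloxy)propyne, via 1-propynyllithium 19 (not isolated), via lithium propynolate 20 (not isolated)
Conditions: nBuLi, THF, −78 °C; tBuOOLi (from tBuOOH + LiN(SiMe3)2), −78 → 0 °C; TIPSOTf, −78 → 0 °C
Reagents that add atoms: tert-butyl hydroperoxide, CC(C)(C)OO; triisopropylsilyl trifluoromethanesulfonate, CC(C)[Si](OS(=O)(=O)C(F)(F)F)(C(C)C)C(C)C
Why: Oxidation of a lithium acetylide by lithium tert-butyl peroxide to the lithium ynolate, then O-silylation with the bulky, hard silyl triflate, is the standard one-flask route from terminal alkynes to triisopropylsiloxyalkynes.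

**Step 13**
Reactants: 18 3-(5,7-dimethoxy-2-methyl-4-oxo-4H-chromen-6-yl)-2-[(R)-6-methyl-2-oxo-5,6-dihydro-2H-pyran-4-yl]propanoyl chloride; 21 1-(triisopropylsiloxy)propyne
Product: 26 (R)-5-[(5,7-dimethoxy-2-methyl-4-oxo-4H-chromen-6-yl)methyl]-8-hydroxy-3,7-dimethyl-6-(triisopropylsiloxy)isochroman-1-one, via vinylketene 22 (not isolated), via cyclobutenone 23 (not isolated), via dienylketene 24 (not isolated), via cyclohexadienone 25 (not isolated)
Conditions: 18 added slowly to 21 (2.5 equiv) and iPr2NEt (1.5 equiv), toluene, 0 °C → rt; filter under argon; 105 °C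
Reagents that add atoms: none
Why: Proposed new method: iPr2NEt removes the proton of 18 that is alpha to the acyl chloride and vinylogously alpha to the lactone carbonyl, chloride leaves, and the electrophilic central carbon (C8) of vinylketene 22 is attacked by the nucleophilic methyl-bearing carbon of 21, so that the [2+2] adduct 23 holds the new C7–C8 and C5–C6 bonds. On heating, 23 opens reversibly by conrotatory 4π cleavage of its C8–C5 bond to dienylketene 24, and the isomer whose lactone alkene lies cis to the ketene arm closes ring C by a disrotatory 6π electrocyclisation that joins C8 to the lactone alpha carbon C8a; dienone 25, a β-keto lactone with an acidic C8a–H, enolises to the chelated C8 phenol. The closest known reaction type is the Danheiser benzannulation of siloxyalkynes with vinylketenes released from cyclobutenones or by Wolff rearrangement of unsaturated diazo ketones, and amine dehydrochlorination is the classical entry to ketene [2+2] chemistry; what is new is the union of the two on a lactone-conjugated vinylketene. No lasting stereocentre is made: the alpha carbon of 18, the quaternary carbon of 23 and C8a of 25 all end as sp2 ring atoms, and C3 lies outside the reacting array and keeps its R configuration. The step needs regioselectivity in the [2+2] event, secured by the polarity of the ynol ether (methyl carbon to ketene carbonyl carbon, which puts methyl on C7 between the two oxygens), and it needs the ketene to be caught before it dimerises, secured by slow addition of 18 to an excess of 21. Oxa-6π closure of 22 to a pyranone is excluded because the ring alkene holds the ketene carbon trans to the lactone carbonyl, and acylation of the product phenol is avoided because the phenol appears only in the heating stage, when no ketene source is left.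

**Step 14**
Reactants: 26 (R)-5-[(5,7-dimethoxy-2-methyl-4-oxo-4H-chromen-6-yl)methyl]-8-hydroxy-3,7-dimethyl-6-(triisopropylsiloxy)isochroman-1-one
Product: 27 (R)-5-[(5,7-dimethoxy-2-methyl-4-oxo-4H-chromen-6-yl)methyl]-6,8-dihydroxy-3,7-dimethylisochroman-1-one
Conditions: Bu4NF, AcOH, THF, 0 °C
Reagents that add atoms: none
Why: Fluoride cleavage of an aryl silyl ether, driven by the Si–F bond; acetic acid buffers the phenoxide so that the lactone and the chromone are not exposed to base.

**Step 15**
Reactants: 27 (R)-5-[(5,7-dimethoxy-2-methyl-4-oxo-4H-chromen-6-yl)methyl]-6,8-dihydroxy-3,7-dimethylisochroman-1-one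
Product: 28 (R)-6,8-dihydroxy-5-[(5-hydroxy-7-methoxy-2-methyl-4-oxo-4H-chromen-6-yl)methyl]-3,7-dimethylisochroman-1-one (CNP0180307.1)
Conditions: BCl3 (5 equiv), CH2Cl2, −78 → 0 °C; then H2O
Reagents that add atoms: none
Why: Chelation-directed aryl methyl ether cleavage: BCl3 binds between the chromone C4 carbonyl and the peri C5 methoxy oxygen in a six-membered chelate and chloride removes only that methyl group, while the chromone C7 methoxy group has no carbonyl neighbour.

**Compound list**
1 | 4-hydroxy-2,6-dimethoxybenzaldehyde | COc1cc(O)cc(OC)c1C=O | starting material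
2 | 4-hydroxy-3-iodo-2,6-dimethoxybenzaldehyde | COc1cc(O)c(I)c(OC)c1C=O | intermediate
3 | propyne | CC#C | starting material
4 | 3-(but-2-ynoyl)-4-hydroxy-2,6-dimethoxybenzaldehyde (ynone, not isolated) | COc1cc(O)c(C(=O)C#CC)c(OC)c1C=O | intermediate
5 | 5,7-dimethoxy-2-methyl-4-oxo-4H-chromene-6-carbaldehyde | COc1cc2oc(C)cc(=O)c2c(OC)c1C=O | intermediate
6 | 6-(hydroxymethyl)-5,7-dimethoxy-2-methyl-4H-chromen-4-one | COc1cc2oc(C)cc(=O)c2c(OC)c1CO | intermediate
7 | 6-(bromomethyl)-5,7-dimethoxy-2-methyl-4H-chromen-4-one | COc1cc2oc(C)cc(=O)c2c(OC)c1CBr | intermediate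
8 | ethyl (R)-3-hydroxybutanoate | C[C@@H](O)CC(=O)OCC | starting material
9 | tert-butyl acetate | CC(=O)OC(C)(C)C | starting material
10 | tert-butyl (R)-5-hydroxy-3-oxohexanoate | C[C@@H](O)CC(=O)CC(=O)OC(C)(C)C | intermediate
11 | (R)-4-hydroxy-6-methyl-5,6-dihydro-2H-pyran-2-one | C[C@@H]1CC(O)=CC(=O)O1 | intermediate
12 | (R)-6-methyl-2-oxo-5,6-dihydro-2H-pyran-4-yl 4-methylbenzenesulfonate | C[C@@H]1CC(OS(=O)(=O)c2ccc(C)cc2)=CC(=O)O1 | intermediate
13 | di-tert-butyl malonate | CC(C)(C)OC(=O)CC(=O)OC(C)(C)C | starting material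
14 | di-tert-butyl 2-[(R)-6-methyl-2-oxo-5,6-dihydro-2H-pyran-4-yl]malonate | C[C@@H]1CC(C(C(=O)OC(C)(C)C)C(=O)OC(C)(C)C)=CC(=O)O1 | intermediate
15 | di-tert-butyl 2-[(5,7-dimethoxy-2-methyl-4-oxo-4H-chromen-6-yl)methyl]-2-[(R)-6-methyl-2-oxo-5,6-dihydro-2H-pyran-4-yl]malonate | C[C@@H]1CC(C(Cc2c(OC)cc3oc(C)cc(=O)c3c2OC)(C(=O)OC(C)(C)C)C(=O)OC(C)(C)C)=CC(=O)O1 | intermediate
16 | 2-[(5,7-dimethoxy-2-methyl-4-oxo-4H-chromen-6-yl)methyl]-2-[(R)-6-methyl-2-oxo-5,6-dihydro-2H-pyran-4-yl]malonic acid (not isolated) | C[C@@H]1CC(C(Cc2c(OC)cc3oc(C)cc(=O)c3c2OC)(C(=O)O)C(=O)O)=CC(=O)O1 | intermediate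
17 | 3-(5,7-dimethoxy-2-methyl-4-oxo-4H-chromen-6-yl)-2-[(R)-6-methyl-2-oxo-5,6-dihydro-2H-pyran-4-yl]propanoic acid (both epimers at C2) | C[C@@H]1CC(C(Cc2c(OC)cc3oc(C)cc(=O)c3c2OC)C(=O)O)=CC(=O)O1 | intermediate
18 | 3-(5,7-dimethoxy-2-methyl-4-oxo-4H-chromen-6-yl)-2-[(R)-6-methyl-2-oxo-5,6-dihydro-2H-pyran-4-yl]propanoyl chloride (both epimers at C2) | C[C@@H]1CC(C(Cc2c(OC)cc3oc(C)cc(=O)c3c2OC)C(=O)Cl)=CC(=O)O1 | intermediate
19 | 1-propynyllithium (not isolated) | CC#C[Li] | intermediate
20 | lithium prop-1-yn-1-olate (not isolated) | CC#C[O-].[Li+] | intermediate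
21 | 1-(triisopropylsiloxy)propyne | CC#CO[Si](C(C)C)(C(C)C)C(C)C | intermediate
22 | 3-(5,7-dimethoxy-2-methyl-4-oxo-4H-chromen-6-yl)-2-[(R)-6-methyl-2-oxo-5,6-dihydro-2H-pyran-4-yl]prop-1-en-1-one (vinylketene, not isolated) | C[C@@H]1CC(C(Cc2c(OC)cc3oc(C)cc(=O)c3c2OC)=C=O)=CC(=O)O1 | intermediate
23 | 4-[(5,7-dimethoxy-2-methyl-4-oxo-4H-chromen-6-yl)methyl]-2-methyl-4-[(R)-6-methyl-2-oxo-5,6-dihydro-2H-pyran-4-yl]-3-(triisopropylsiloxy)cyclobut-2-en-1-one (both epimers at C4, not isolated) | C[C@@H]1CC(C2(Cc3c(OC)cc4oc(C)cc(=O)c4c3OC)C(=O)C(C)=C2O[Si](C(C)C)(C(C)C)C(C)C)=CC(=O)O1 | intermediate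
24 | 5-(5,7-dimethoxy-2-methyl-4-oxo-4H-chromen-6-yl)-2-methyl-4-[(R)-6-methyl-2-oxo-5,6-dihydro-2H-pyran-4-yl]-3-(triisopropylsiloxy)penta-1,3-dien-1-one (dienylketene, alkene isomers interconvert through 23, not isolated) | C[C@@H]1CC(C(Cc2c(OC)cc3oc(C)cc(=O)c3c2OC)=C(O[Si](C(C)C)(C(C)C)C(C)C)C(C)=C=O)=CC(=O)O1 | intermediate
25 | (3R)-5-[(5,7-dimethoxy-2-methyl-4-oxo-4H-chromen-6-yl)methyl]-3,7-dimethyl-6-(triisopropylsiloxy)-3,4-dihydro-1H-isochromene-1,8(8aH)-dione (C8a undefined, not isolated) | C[C@@H]1CC2=C(Cc3c(OC)cc4oc(C)cc(=O)c4c3OC)C(O[Si](C(C)C)(C(C)C)C(C)C)=C(C)C(=O)C2C(=O)O1 | intermediate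
26 | (R)-5-[(5,7-dimethoxy-2-methyl-4-oxo-4H-chromen-6-yl)methyl]-8-hydroxy-3,7-dimethyl-6-(triisopropylsiloxy)isochroman-1-one | C[C@@H]1Cc2c(Cc3c(OC)cc4oc(C)cc(=O)c4c3OC)c(O[Si](C(C)C)(C(C)C)C(C)C)c(C)c(O)c2C(=O)O1 | intermediate
27 | (R)-5-[(5,7-dimethoxy-2-methyl-4-oxo-4H-chromen-6-yl)methyl]-6,8-dihydroxy-3,7-dimethylisochroman-1-one | C[C@@H]1Cc2c(Cc3c(OC)cc4oc(C)cc(=O)c4c3OC)c(O)c(C)c(O)c2C(=O)O1 | intermediate
28 | (R)-6,8-dihydroxy-5-[(5-hydroxy-7-methoxy-2-methyl-4-oxo-4H-chromen-6-yl)methyl]-3,7-dimethylisochroman-1-one | COc1cc2oc(C)cc(=O)c2c(O)c1Cc1c(O)c(C)c(O)c2c1C[C@@H](C)OC2=O | target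

**Step count**
Total steps: 15.
Longest linear sequence: 10 steps (1 → 2 → 5 → 6 → 7 → 15 → 17 → 18 → 26 → 27 → 28). The branch from 8 through 10, 11, 12 and 14 is equally long.

**Steps most likely to fail**

*Step 13.*
- What may go wrong:
  - Self-reaction of the ketene (dimerisation, or acylation of its own enolate precursor) may outpace the [2+2] capture.
  - Protonation of the ynol ether by the ammonium salt may do the same.
  - The crowded 6π closure to a hexasubstituted ring may lag behind decay of the ketene.
- A harmless deviation: stepwise collapse of the first-formed zwitterion at the far end of the extended enolate would only exchange the places of the free and the silylated oxygen. Step 14 erases that difference.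
- Fallback: ring C is built by polar chemistry. The fallback sets out from 18 and comes back at 27.
- First stage: 18 C-acylates the magnesium enolate of potassium ethyl 2-methylmalonate (MgCl2, Et3N, MeCN). This gives 2-(ethoxycarbonyl)-5-(5,7-dimethoxy-2-methyl-4-oxo-4H-chromen-6-yl)-2-methyl-4-[(R)-6-methyl-2-oxo-5,6-dihydro-2H-pyran-4-yl]-3-oxopentanoic acid F1.
- Second stage: F1 loses CO2 on acidic work-up and gives ethyl 5-(5,7-dimethoxy-2-methyl-4-oxo-4H-chromen-6-yl)-2-methyl-4-[(R)-6-methyl-2-oxo-5,6-dihydro-2H-pyran-4-yl]-3-oxopentanoate F2.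
- Ring closure: DBU in toluene at 80 °C forms the extended enolate. Its lactone alpha carbon attacks the ester carbonyl in a Dieckmann-type Claisen cyclisation. Loss of ethanol and enolisation give resorcinol 27. In this variant the former acyl chloride carbon ends as C6 and the ester carbon as C8.

*Step 9.*
- What may go wrong: the ambident anion may be alkylated at the lactone alpha carbon or on oxygen instead of at the malonate carbon. The labile benzylic bromide may also ionise and condense with itself before it is captured.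
- Fallback: the order of the two C–C bond formations is reversed. The fallback sets out from 7, 13 and 11 and comes back at 15.
- Benzylmalonate: 13 is alkylated first with 7 (NaH, THF), where only one carbon site is available. This gives di-tert-butyl 2-[(5,7-dimethoxy-2-methyl-4-oxo-4H-chromen-6-yl)methyl]malonate F3.
- Chloride: 11 is converted with (COCl)2 and catalytic DMF into (R)-4-chloro-6-methyl-5,6-dihydro-2H-pyran-2-one F4.
- Coupling: the sodium salt of F3 displaces chloride from F4 by addition–elimination (DMF, 50 °C). The quaternary carbon then arises at an electrophile that has a single reactive site and no sulfur centre.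

*Step 8.*
- What may go wrong: the carbanion may attack sulfur, which amounts to detosylation. Alternatively, γ-deprotonation followed by eliminative opening of the lactone would also endanger the stereocentre.
- Fallback: the lactone is built around the malonate. The fallback sets out from 13 and comes back at 14; purchased (R)-propylene oxide and ethyl propiolate take the place of 8 to 12.
- Ynoate: lithiated ethyl propiolate opens (R)-propylene oxide at its CH2 terminus (nBuLi, BF3·OEt2, THF, −78 °C) with retention at the carbinol carbon. This gives ethyl (R)-5-hydroxyhex-2-ynoate F5.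
- Addition: Michael addition of sodium di-tert-butyl malonate to F5 gives ethyl (5R)-3-[bis(tert-butoxycarbonyl)methyl]-5-hydroxyhex-2-enoate F6.
- Lactonisation: the alkene isomers of F6 equilibrate through the delocalised anion. The isomer with the hydroxyalkyl arm cis to the ester lactonises to 14.

**Further compounds**
F1 | step 13 | 2-(ethoxycarbonyl)-5-(5,7-dimethoxy-2-methyl-4-oxo-4H-chromen-6-yl)-2-methyl-4-[(R)-6-methyl-2-oxo-5,6-dihydro-2H-pyran-4-yl]-3-oxopentanoic acid | C[C@@H]1CC(C(Cc2c(OC)cc3oc(C)cc(=O)c3c2OC)C(=O)C(C)(C(=O)O)C(=O)OCC)=CC(=O)O1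
F2 | step 13 | ethyl 5-(5,7-dimethoxy-2-methyl-4-oxo-4H-chromen-6-yl)-2-methyl-4-[(R)-6-methyl-2-oxo-5,6-dihydro-2H-pyran-4-yl]-3-oxopentanoate | C[C@@H]1CC(C(Cc2c(OC)cc3oc(C)cc(=O)c3c2OC)C(=O)C(C)C(=O)OCC)=CC(=O)O1
F3 | step 9 | di-tert-butyl 2-[(5,7-dimethoxy-2-methyl-4-oxo-4H-chromen-6-yl)methyl]malonate | COc1cc2oc(C)cc(=O)c2c(OC)c1CC(C(=O)OC(C)(C)C)C(=O)OC(C)(C)C
F4 | step 9 | (R)-4-chloro-6-methyl-5,6-dihydro-2H-pyran-2-one | C[C@@H]1CC(Cl)=CC(=O)O1
F5 | step 8 | ethyl (R)-5-hydroxyhex-2-ynoate | C[C@@H](O)CC#CC(=O)OCC
F6 | step 8 | ethyl (5R)-3-[bis(tert-butoxycarbonyl)methyl]-5-hydroxyhex-2-enoate (alkene isomers) | C[C@@H](O)CC(=CC(=O)OCC)C(C(=O)OC(C)(C)C)C(=O)OC(C)(C)C
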